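Atom labels C8–C24 and O7, O11 are the positions in the heavy-atom order of the target SMILES: C8 carries the angelate, C10 the free hydroxyl, C12 and C22 are the two quaternary carbons, C17 is the ketone, C20 carries methyl C21, and C24 is the acetoxymethyl carbon.

## The problem

The target is a bicyclo[3.1.1]heptanone whose two one-carbon bridges (C12 and C15) are tied together, on the face away from the ketone bridge C20–C19–C17, by the four-carbon chain C10–C9–C8–C22. This gives a six-membered ring A, a seven-membered ring B and the cyclobutane C12–C14–C15–C16 in one cage. Of the eight stereocentres, C12 and C16 follow by necessity from a cis C14–C15 relationship, because only one way of bridging the four-membered ring is possible. C22 (methyl against acetoxymethyl) must be set relative to C15 and is the least obvious centre. The remaining centres can be relayed: the cage face sets C20, the C22 substituents set the neighbouring C8 oxygen, and the C8 hydroxyl can deliver hydride to C10 to give the 1,3-anti pattern. Three oxygens must end up differently substituted (angelate at O7, free hydroxyl at O11, acetate on C24), and the two secondary ones are equally hindered, so they have to be told apart by the order in which they are made. The angelate isomerises to the tiglate under nucleophilic or basic conditions, the β-oxygenated ketone stages can eliminate or undergo retro-aldol cleavage, and the strained C12–C16 bond sits between two carbonyl groups and can be cleaved by strong one-electron donors. The enabling feature is that C12 and C16 are the α-carbons of the C10 and C17 carbonyl groups: the cyclobutane bond C12–C16 is the central bond of a 1,4-diketone, and the two carbons are 1,4-related across the C14–C15 bond.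

## Retrosynthesis

**Ester and silyl groups (27 ⇐ 26 ⇐ 24).** The last bonds cut are the O11–Si bond and the O7–angeloyl bond. The angelate is introduced as late as possible, onto alcohol 24 in which O11 is silylated and C24 already carries its acetate, so that no later step can isomerise or migrate it. The forward reactions are a Yamaguchi acylation of a hindered alcohol and a fluoride desilylation.

**Telling the three oxygens apart (24 ⇐ 22 ⇐ 21 ⇐ 20).** The O11–H bond and the acetyl position are traced back to β-hydroxy ketone 20. An Evans–Tishchenko reduction forms the C10–H bond from the C8 hydroxyl and leaves its acetyl group on O8, so in 21 only O11 is free and can be silylated (22). Unmasking the C24 alcohol lets the acetyl group move to the primary oxygen (24). A directed borohydride reduction would set C10 equally well but would give a diol with two indistinguishable secondary hydroxyls.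

**C8–O and C20–C21 (20 ⇐ 18 ⇐ 17).** The C8 oxygen is removed to the seven-ring enone of 18 (conjugate borylation and oxidation in the forward direction, controlled by the neighbouring C22). The C21 methyl is removed to the six-ring enone of 17 (cuprate addition from the open face). Both cuts end at tricyclic bis-enone 17, which has no sp3 stereocentre outside the cage and C22.

**C12–C16 (17 ⇐ 15).** Cutting the central bond of the 1,4-diketone opens the cyclobutane and removes two stereocentres and the cage, leaving cis-fused bicyclic bis-enone 15. Every other single-bond cut of the cage keeps a four-membered ring in the precursor; this one replaces it by a six/seven-fused bicycle. The forward reaction must couple two enolate carbons within one molecule.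

- The seven-ring ketone is carried as an enone and not as a 3-methoxy enone. Either group makes C9 vinylic, so that only C12 can be deprotonated. A methoxy group at C8, next to quaternary C22, is the regioisomer that enol ether formation from the 1,3-dione disfavours. The enone comes regiospecifically from a Stork–Danheiser transposition.

**Oxidation level and C13 (15 ⇐ 14 ⇐ 13 ⇐ 12 ⇐ 10).** The C17 carbonyl is removed to cyclohexene 14 (allylic oxidation forward) and the C12–C13 bond to 13 (α′-methylation forward). The enone of 12 is traced to vinylogous ester 10, whose ketone sits at C8. This is the regioisomer in which C22 is an α-carbon and can be alkylated.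

**C22–C23 (10 ⇐ 9).** The quaternary centre is made last of the ring B carbons, by methylating cyclic β-keto ester 9 from the face away from ring A. Setting C22 in an open chain next to C15 would offer no comparable control.

**C9–C10, ring B (9 ⇐ 8 ⇐ 7).** The seven-membered ring is opened at the C9–C10 bond of tricarbonyl compound 8, giving a cyclohexene with an acetoacetate arm at C15 and a Weinreb amide arm at C14 (7). The forward step is an intramolecular acylation of an acetoacetate dianion.

**C12–C14 and C15–C22 (7 ⇐ 4 ⇐ 2 + 3).** The C12–C14 bond is cut by a retro-Ireland–Claisen step, which returns the alkene to C14=C20 and puts an acetate on C19, cis to the C15 arm (4). The C15–C22 bond is then cut to meso diacetate 2 and methyl acetoacetate 3. One catalytic asymmetric allylic alkylation sets the absolute configuration, and the sigmatropic shift transfers it to C14 with the cis relationship the key step needs.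

**Diacetate (2 ⇐ 1).** The meso diacetate comes from cyclohexa-1,3-diene 1 by 1,4-diacetoxylation.

## Roads not taken

**Alternative 1:** The cut is the C15–C22 bond, so that ring B closes onto a preformed 1-acetylcyclobutene. In the forward step, Fe(acac)3 and phenylsilane transfer a hydrogen atom to a 1,1-disubstituted alkene, and the tertiary C22 radical adds to C15 to give the acetyl-substituted bicyclo[4.1.1]octane A1.
- Merits: the radical conjugate cyclisation is a known, mild reaction that makes a quaternary carbon. The C8 and C10 oxygens are set in the open chain beforehand, so the late differentiation of hydroxyls disappears. In this respect it is better than the chosen plan.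
- Weak points: the substrate is an enantiopure, fully substituted cyclobutene with quaternary C12, which is the hardest part of the molecule and has to be made by other means. The seven-membered closure competes with simple reduction of the radical. C22 is formed with only methyl against alkoxymethyl to distinguish its faces. Ring A still has to be built afterwards from the acetyl group.
- Comparison: the chosen plan must set an unprecedented ring closure against the known key step of this road. In return it makes the cyclobutane, both its new stereocentres and the cage in one operation from a bicycle that catalytic asymmetric chemistry supplies.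

**Alternative 2:** The cuts are C16–C17 and C17–C19, with C17 coming from carbon monoxide. Thexylborane hydroborates an isopropenyl group and then a cyclobutene, and carbonylation–oxidation of the boracycle gives the bicyclo[3.1.1]heptan-2-one A2.
- Merits: two C–C bonds and the ketone form at once, and C20 is set by hydroboration without a cuprate, which is as good as the chosen plan for that centre.
- Weak points: the substrate is again a substituted cyclobutene. The regiochemistry of its hydroboration next to two hindered carbons is not secured, and the boracycle must span 1,3-positions of a four-membered ring. Most seriously, ring B is still missing in A2: two neopentyl oxymethyl arms would have to be joined through C9 late in the route.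
- Comparison: the chosen plan closes ring B early by an ordinary acylation and never has to construct a cyclobutene.

**Alternative 3:** The cut is the C19–C20 bond, formed as an alkene from a sulfone bridging C19 and C20. The Ramberg–Bäcklund rearrangement (KOH, CCl4) contracts a bridged thiepane dioxide to the tricyclic allylic ketal A3.
- Merits: the extrusion of SO2 is irreversible and tolerates strain. A3 has its alkene exactly where the enone for the methyl addition is needed, and its ring B oxygens are already in place. On both counts it is as good as or better than the chosen plan.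
- Weak points: the cyclobutane–cycloheptane core must already exist with cis handles on C14 and C16. The thiepane has to be closed by a displacement next to a ketal carbon, and α-halogenation must choose between C19 and C20.
- Comparison: the step count before A3 is high and the cyclobutane problem is only moved. The chosen plan has the unproven step, but reaches the same enone stage directly from a bicyclic precursor.

Key step: step 11

Assumption: whichever enantiomer of the DACH-phenyl Trost ligand ionises the acetate at C15 of 2 is used.

## Route

Step 1
Reactants: 1 cyclohexa-1,3-diene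
Product: 2 cis-cyclohex-2-ene-1,4-diyl diacetate (meso)
Conditions: Pd(OAc)2 (5 mol %), LiOAc, LiCl (cat.), p-benzoquinone, AcOH, rt
Reagents that add atoms: acetic acid, CC(=O)O
Why: Bäckvall palladium-catalysed 1,4-diacetoxylation of a conjugated diene; with catalytic chloride both acetates end on the same ring face, so the meso cis-diacetate forms and no stereocentre needs control yet.

Step 2
Reactants: 2 cis-cyclohex-2-ene-1,4-diyl diacetate; 3 methyl acetoacetate
Product: 4 methyl 2-(cis-4-acetoxycyclohex-2-enyl)-3-oxobutanoate (C15 as in the SMILES, C22 epimers)
Conditions: NaH, Pd2(dba)3·CHCl3 (2.5 mol %), DACH-phenyl Trost ligand (7.5 mol %, enantiomer as required for 4), THF, 0 °C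
Reagents that add atoms: none
Why: Trost asymmetric allylic alkylation (Tsuji–Trost desymmetrisation): the chiral zerovalent palladium catalyst ionises one enantiotopic acetate and the soft keto ester anion attacks anti to the metal, so net retention puts the new C15–C22 bond cis to the remaining acetate and fixes the absolute configuration of C15.

Step 3
Reactants: 4 methyl 2-(cis-4-acetoxycyclohex-2-enyl)-3-oxobutanoate
Product: 7 cis-disubstituted cyclohexene Weinreb amide (C14 arm CH2C(=O)N(OMe)Me; C15 arm acetoacetate), via bis-silyl ketene acetal 5 (not isolated), via carboxylic acid 6 (not isolated)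
Conditions: LiN(i-Pr)2 (2.3 equiv), Me3SiCl, THF, −78 °C to 50 °C; 1 M HCl; then MeNHOMe·HCl, EDC·HCl, Et3N, CH2Cl2
Reagents that add atoms: N,O-dimethylhydroxylamine hydrochloride, CNOC.Cl
Why: Ireland–Claisen rearrangement: the silyl ketene acetal of the allylic acetate delivers C12 suprafacially from O–C19 to C14, cis to the C15 arm, and moves the alkene to C19=C20. The keto ester travels as its silyl enol ether, and carbodiimide coupling turns the acid into the Weinreb amide.

Step 4
Reactants: 7 cis-disubstituted cyclohexene Weinreb amide
Product: 8 cis-fused bicyclic diketo ester (ring B: C8 and C10 ketones, CO2Me on C22; ring A: C19=C20 alkene)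
Conditions: NaH (1.1 equiv), THF, 0 °C; n-BuLi (1.1 equiv), −78 to 0 °C; 1 M HCl
Reagents that add atoms: none
Why: Weiler dianion acylation run intramolecularly: only the γ-carbanion C9 of the acetoacetate dianion is reactive enough to attack the Weinreb amide, whose chelated tetrahedral intermediate survives until work-up. The C9–C10 bond and ring B therefore form without the five-ring C22 acylation that an alkoxide-mediated condensation would allow.

Step 5
Reactants: 8 cis-fused bicyclic diketo ester
Product: 9 methyl vinylogous ester (C8 ketone, C9=C10–OMe, CO2Me on C22)
Conditions: MeOH, TsOH (cat.), 3 Å molecular sieves, 40 °C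
Reagents that add atoms: methanol, CO
Why: Acid-catalysed enol etherification of a cyclic 1,3-dione: methanol adds to the C10 carbonyl, which is flanked by a CH2 group. The C8 carbonyl is shielded by C22 and held in the chelated keto ester enol, so C9 becomes vinylic and the ketone stays at C8.

Step 6
Reactants: 9 methyl vinylogous ester
Product: 10 C22-methylated vinylogous ester (C22: CH3 and CO2Me)
Conditions: Cs2CO3, MeI, MeCN, rt
Reagents that add atoms: iodomethane, CI
Why: Alkylation of a cyclic β-keto ester at its only acidic carbon; the cis-fused ring A covers one face of the C22 enolate, so iodomethane enters from the convex face and the methyl group ends cis to H15, which sets quaternary C22.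

Step 7
Reactants: 10 C22-methylated vinylogous ester
Product: 12 bicyclic enone alcohol (C10 ketone, C8=C9 alkene, CH2OH on C22), via diol enol ether 11 (not isolated)
Conditions: LiAlH4, Et2O, 0 °C; then 10 % aq. HCl, rt
Reagents that add atoms: none
Why: Stork–Danheiser sequence: hydride reduces the C8 carbonyl of the vinylogous ester and the ester to the C24 alcohol, and acid hydrolysis of the enol ether with loss of water moves the carbonyl to C10 and gives the C8=C9 enone; no stereocentre is touched.

Step 8
Reactants: 12 bicyclic enone alcohol
Product: 13 silyl ether of 12 (C24–OSiMe2t-Bu)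
Conditions: t-BuMe2SiCl, imidazole, DMF, rt
Reagents that add atoms: tert-butyldimethylsilyl chloride, CC(C)(C)[Si](C)(C)Cl
Why: Imidazole-mediated silylation of the primary neopentyl alcohol; the silyl ether withstands the amide bases, the cuprate and the oxidants of the following steps.

Step 9
Reactants: 13 silyl ether of 12
Product: 14 C12-methyl enone (C12 epimers)
Conditions: LiN(i-Pr)2 (1.05 equiv), THF, −78 °C; MeI
Reagents that add atoms: iodomethane, CI
Why: Kinetic α′-deprotonation of the enone (C9 is vinylic, C22 has no hydrogen) and SN2 methylation install C13; the configuration at C12 does not matter because this carbon is enolised again in step 11.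

Step 10
Reactants: 14 C12-methyl enone
Product: 15 cis-fused bis-enone (ring A: C17 ketone, C19=C20; ring B: C10 ketone, C8=C9)
Conditions: CrO3, 3,5-dimethylpyrazole, CH2Cl2, −20 °C
Reagents that add atoms: chromium trioxide, O=[Cr](=O)=O
Why: Allylic oxidation with the CrO3–3,5-dimethylpyrazole complex: hydrogen abstraction at the unhindered allylic methylene C17 and oxygenation at that terminus give the C17 enone with the alkene kept at C19=C20; the ring-fusion C14–H is tertiary and shielded.

Step 11
Reactants: 15 cis-fused bis-enone
Product: 17 tricyclic bis-enone (cyclobutane C12–C14–C15–C16 closed), via dilithium bis-enolate 16 (not isolated)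
Conditions: LiN(i-Pr)2 (2.2 equiv), THF, −78 °C; then slow addition to Fe(acac)3 (2.2 equiv), THF, −78 to 0 °C
Reagents that add atoms: none
Why: Proposed new method: Two equivalents of LiN(i-Pr)2 remove the only α′ protons (C12–H and one C16–H; C9 is vinylic and C22 bears no hydrogen) and give dilithium bis-dienolate 16. Fe(acac)3 (trivalent iron) oxidises one enolate to an α-keto radical, most readily the more substituted C12 enolate; the radical adds to enolate carbon C16 in a 4-exo-trig closure, and a second equivalent of trivalent iron oxidises the resulting C17 ketyl, which makes formation of the strained C12–C16 bond irreversible. The closest known reaction type is the intramolecular oxidative coupling of two lithium enolates with Fe(acac)3 or divalent copper carboxylates to 1,4-dicarbonyl compounds, and the iodine-mediated cyclisation of diester dienolates to cyclobutane-1,2-dicarboxylates; a bridged cyclobutane has not been made in this way. The one ring closed is the cyclobutane C12–C14–C15–C16, which completes the bicyclo[3.1.1]heptenone and the bridged seven-membered ring at the same time. The new stereocentres C12 and C16 are controlled by the cis C14–C15 fusion: only the rotamer with C12 and C16 syn can bond, and it places the bridge C20–C19–C17 and the bridge C10–C9–C8–C22 on opposite faces of the four-membered ring, so no other diastereomer is geometrically possible. The step needs C–C coupling inside one molecule and not O–C coupling, bonding at C9 or C19, or coupling between molecules. The 1,4-relationship of the two enolate carbons across the cis fusion, the absence of spin density at C9 and C19 in the cross-conjugated radicals, and slow addition into a dilute oxidant solution are expected to secure this.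

Step 12
Reactants: 17 tricyclic bis-enone
Product: 18 C20-methyl tricyclic diketone (ring B enone intact)
Conditions: Me2CuLi (from CuI and 2 MeLi; 1.1 equiv), Et2O, −78 °C; aq. NH4Cl–NH3
Reagents that add atoms: lithium dimethylcuprate, [Li+].C[Cu-]C
Why: Conjugate addition of a Gilman cuprate: the reagent reaches C20 from the face opposite the methyl-bearing bridge C12, which sets C20. It should prefer the unhindered bicyclic enone over the ring B enone, whose β-carbon C8 is flanked by quaternary C22.

Step 13
Reactants: 18 C20-methyl tricyclic diketone
Product: 20 β-hydroxy ketone (C8–OH cis to C23; C10 ketone), via boronate 19 (not isolated)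
Conditions: B2pin2 (1.2 equiv), CuCl (5 mol %), DPEphos (5 mol %), NaOt-Bu (10 mol %), MeOH (2 equiv), THF, rt; then NaBO3·4H2O, THF–H2O
Reagents that add atoms: bis(pinacolato)diboron, CC1(C)OB(OC1(C)C)B1OC(C)(C)C(C)(C)O1; sodium perborate, [Na+].[O-]OB=O
Why: Copper-catalysed conjugate borylation of the remaining enone, then oxidation of the C–B bond with retention. The boryl–copper species adds to C8 on the face of the C22 methyl group, away from the silyloxymethyl group, so the C8 oxygen is cis to C23; a chiral bisphosphine can reinforce this bias if needed.

Step 14
Reactants: 20 β-hydroxy ketone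
Product: 21 C8 acetate C10 alcohol (1,3-anti)
Conditions: SmI2 (0.3 equiv), MeCHO (8 equiv), THF, −10 °C
Reagents that add atoms: acetaldehyde, CC=O
Why: Evans–Tishchenko reduction: the C8 hydroxyl forms a hemiacetal with acetaldehyde on trivalent samarium and passes its hydride to C10 within the chelate, which gives the 1,3-anti relationship, leaves the acetyl group on O8 and leaves the new C10 hydroxyl free.

Step 15
Reactants: 21 C8 acetate C10 alcohol
Product: 22 bis-silyl ether (C10–OSiMe2t-Bu, C24–OSiMe2t-Bu, C8–OAc)
Conditions: t-BuMe2SiOTf, 2,6-lutidine, CH2Cl2, −78 to 0 °C
Reagents that add atoms: tert-butyldimethylsilyl trifluoromethanesulfonate, CC(C)(C)[Si](C)(C)OS(=O)(=O)C(F)(F)F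
Why: Silylation of the hindered secondary alcohol with a silyl triflate; O11 is the only free hydroxyl, so no selectivity is required.

Step 16
Reactants: 22 bis-silyl ether
Product: 24 C24 acetate C8 alcohol (C10 silyl ether kept), via primary alcohol 23 (not isolated)
Conditions: Bu4NF (1.1 equiv), THF, 0 °C to rt
Reagents that add atoms: none
Why: Fluoride cleaves the unhindered primary silyl ether faster than the neopentyl secondary one, and the freed C24 alkoxide takes the acetyl group from O8 through a six-membered cyclic intermediate (1,3-O,O-acyl migration), the primary ester being the more stable.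

Step 17
Reactants: 24 C24 acetate C8 alcohol; 25 angelic acid
Product: 26 silyl-protected target (C8 angelate, C24 acetate, C10–OSiMe2t-Bu)
Conditions: 25, 2,4,6-trichlorobenzoyl chloride, Et3N, toluene, rt; then 24, 80 °C
Reagents that add atoms: none
Why: Yamaguchi esterification: the mixed trichlorobenzoic anhydride of angelic acid acylates the hindered C8 hydroxyl on heating, and leaving out nucleophilic catalysts keeps the (Z)-alkene from isomerising to the tiglate.

Step 18
Reactants: 26 silyl-protected target
Product: 27 CNP0212099.1
Conditions: HF·pyridine, pyridine, THF, 0 °C to rt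
Reagents that add atoms: none
Why: Fluoride cleavage of the secondary silyl ether under mildly acidic HF·pyridine frees the C10 hydroxyl and leaves the angelate, the acetate and the ketone untouched.

## Compound list

1 | cyclohexa-1,3-diene | C1=CC=CCC1 | starting material
2 | cis-cyclohex-2-ene-1,4-diyl diacetate (meso) | CC(=O)O[C@@H]1C=C[C@H](OC(C)=O)CC1 | intermediate
3 | methyl acetoacetate | COC(=O)CC(C)=O | starting material
4 | methyl 2-(cis-4-acetoxycyclohex-2-enyl)-3-oxobutanoate (acetate on C19 and keto ester on C15 on the same face; C22 epimers) | CC(=O)O[C@@H]1C=C[C@@H](CC1)C(C(C)=O)C(=O)OC | intermediate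
5 | bis(trimethylsilyl) derivative of 4 (silyl ketene acetal of the acetate, silyl enol ether of the keto ester) | C=C(O[Si](C)(C)C)O[C@@H]1C=C[C@@H](CC1)C(C(=O)OC)=C(C)O[Si](C)(C)C | intermediate (not isolated)
6 | cis-2-(6-(1-methoxy-1,3-dioxobutan-2-yl)cyclohex-2-enyl)acetic acid | OC(=O)C[C@H]1C=CCC[C@H]1C(C(C)=O)C(=O)OC | intermediate (not isolated)
7 | Weinreb amide of 6 (C14 arm CH2C(=O)N(OMe)Me, C15 arm acetoacetate, cis) | CON(C)C(=O)C[C@H]1C=CCC[C@H]1C(C(C)=O)C(=O)OC | intermediate
8 | cis-fused bicyclo[5.4.0]undecene diketo ester (C8 and C10 ketones, CO2Me on C22, C19=C20) | O=C1CC(=O)C[C@H]2C=CCC[C@H]2C1C(=O)OC | intermediate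
9 | methyl vinylogous ester of 8 (C8 ketone, C9=C10–OMe) | O=C1C=C(OC)C[C@H]2C=CCC[C@H]2C1C(=O)OC | intermediate
10 | C22-methylated vinylogous ester (CH3 cis to H15, CO2Me cis to C16) | O=C1C=C(OC)C[C@H]2C=CCC[C@H]2[C@@]1(C)C(=O)OC | intermediate
11 | diol enol ether from reduction of 10 (C8–OH, C24–OH, C9=C10–OMe) | OC1C=C(OC)C[C@H]2C=CCC[C@H]2[C@@]1(C)CO | intermediate (not isolated)
12 | cis-fused enone alcohol (C10 ketone, C8=C9, C22 with CH3 and CH2OH) | C1=CC(=O)C[C@H]2C=CCC[C@H]2[C@@]1(C)CO | intermediate
13 | tert-butyldimethylsilyl ether of 12 | C1=CC(=O)C[C@H]2C=CCC[C@H]2[C@@]1(C)CO[Si](C)(C)C(C)(C)C | intermediate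
14 | C12-methyl derivative of 13 (C12 epimers) | C1=CC(=O)C(C)[C@H]2C=CCC[C@H]2[C@@]1(C)CO[Si](C)(C)C(C)(C)C | intermediate
15 | cis-fused bis-enone (ring A: C17 ketone, C19=C20; ring B: C10 ketone, C8=C9; C12 epimers) | C1=CC(=O)C(C)[C@H]2C=CC(=O)C[C@H]2[C@@]1(C)CO[Si](C)(C)C(C)(C)C | intermediate
16 | dilithium bis-dienolate of 15 (enolates C10=C12 and C17=C16) | C1=CC(O[Li])=C(C)[C@H]2C=CC(O[Li])=C[C@H]2[C@@]1(C)CO[Si](C)(C)C(C)(C)C | intermediate (not isolated)
17 | tricyclic bis-enone (cyclobutane C12–C14–C15–C16; ring A enone; ring B enone; C22 with CH3 and CH2OSiMe2t-Bu) | C1=CC(=O)[C@]2(C)[C@@H]3[C@@H]([C@H]2C(=O)C=C3)[C@@]1(C)CO[Si](C)(C)C(C)(C)C | intermediate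
18 | C20-methyl tricyclic diketone (methyl on the face away from C12; ring B enone intact) | C1=CC(=O)[C@]2(C)[C@@H]3[C@@H]([C@H]2C(=O)C[C@H]3C)[C@@]1(C)CO[Si](C)(C)C(C)(C)C | intermediate
19 | C8 pinacol boronate of 18 (boron cis to C23) | CC1(C)OB(OC1(C)C)[C@@H]1CC(=O)[C@]2(C)[C@@H]3[C@@H]([C@H]2C(=O)C[C@H]3C)[C@@]1(C)CO[Si](C)(C)C(C)(C)C | intermediate (not isolated)
20 | β-hydroxy ketone (C8–OH cis to C23, C10 ketone) | O[C@@H]1CC(=O)[C@]2(C)[C@@H]3[C@@H]([C@H]2C(=O)C[C@H]3C)[C@@]1(C)CO[Si](C)(C)C(C)(C)C | intermediate
21 | C8 acetate C10 alcohol (O7 and O11 anti) | CC(=O)O[C@@H]1C[C@@H](O)[C@]2(C)[C@@H]3[C@@H]([C@H]2C(=O)C[C@H]3C)[C@@]1(C)CO[Si](C)(C)C(C)(C)C | intermediate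
22 | bis-silyl ether of 21 (C10–OSiMe2t-Bu) | CC(=O)O[C@@H]1C[C@@H](O[Si](C)(C)C(C)(C)C)[C@]2(C)[C@@H]3[C@@H]([C@H]2C(=O)C[C@H]3C)[C@@]1(C)CO[Si](C)(C)C(C)(C)C | intermediate
23 | C24 alcohol with acetate still on O7 | CC(=O)O[C@@H]1C[C@@H](O[Si](C)(C)C(C)(C)C)[C@]2(C)[C@@H]3[C@@H]([C@H]2C(=O)C[C@H]3C)[C@@]1(C)CO | intermediate (not isolated)
24 | C24 acetate C8 alcohol (C10–OSiMe2t-Bu) | O[C@@H]1C[C@@H](O[Si](C)(C)C(C)(C)C)[C@]2(C)[C@@H]3[C@@H]([C@H]2C(=O)C[C@H]3C)[C@@]1(C)COC(C)=O | intermediate
25 | angelic acid, (Z)-2-methylbut-2-enoic acid | C/C=C(/C)C(=O)O | starting material
26 | C10 silyl ether of the target | C/C=C(/C)C(=O)O[C@@H]1C[C@@H](O[Si](C)(C)C(C)(C)C)[C@]2(C)[C@@H]3[C@@H]([C@H]2C(=O)C[C@H]3C)[C@@]1(C)COC(C)=O | intermediate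
27 | CNP0212099.1 | C/C=C(/C)C(=O)O[C@@H]1C[C@@H](O)[C@]2(C)[C@@H]3[C@@H]([C@H]2C(=O)C[C@H]3C)[C@@]1(C)COC(C)=O | target

## Step count and risks

Total: 18 steps. Longest linear sequence: 18 steps (1 to 27); 3 and 25 enter as purchased materials.

**Step 11 (key step).** The bis-enolate may couple between molecules, couple through oxygen, or add to the enone groups of product already formed, because closing a bridged four-membered ring is slow. The product's C12–C16 bond may also reopen under electron-rich conditions before work-up.
- Fallback with known reactions, from 15 back to 17: 15 is converted with Me3SiOTf and Et3N into the bis(trimethylsilyl) dienol ether F1. N-Bromosuccinimide brominates the less hindered ring A dienol ether at C16 from the face opposite ring B, giving the C16 bromo enone F2. Bu4NF at −78 °C then releases the C12 enolate, which displaces bromide from the rear in a 4-exo-tet enolate alkylation to give 17.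

**Step 4.** Proton transfer from the amide arm to the dianion, or attack by the softer C22 position with five-ring closure, may outrun the seven-ring acylation.
- Fallback from 6 back to 8: the crude acid 6 is esterified with Me3SiCHN2 to the methyl ester F3, which is cyclised under reversible conditions (NaOMe, MeOH, reflux). Any five-ring C22-acylation product has no acidic hydrogen between its carbonyl groups and reverts, whereas the seven-ring tricarbonyl 8 is drained off as its stabilised enolate.

**Step 10.** Hydrogen abstraction may occur at the ring-fusion C14–H, or oxygen may be delivered to C20, which would transpose the alkene and destroy the C14 stereocentre; over-oxidation is also possible.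
- Fallback from 14 back to 15: SeO2 (cat.) with t-BuOOH oxidises through an ene reaction and a [2,3]-shift, which returns the double bond to C19=C20 and puts the hydroxyl on the allylic methylene C17, giving the allylic alcohol F4. Dess–Martin periodinane then gives 15.

**Step 12.** The cuprate may also add to the ring B enone at C8 (insufficient site selectivity), or electron transfer to the strained diketone may cleave the cyclobutane.
- Fallback from 17 back to 20: thiophenol and Et3N add reversibly, and so selectively, to the unhindered C20, giving the phenylthio adduct F5. The ring B enone is then borylated and oxidised as in step 13, the sulfide is oxidised with mCPBA at −78 °C, and warming expels the sulfoxide to return the ring A enone in the hydroxy enone F6. An excess of Me2CuLi now meets a single enone and gives 20.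

**Step 13.** Boryl–copper addition at the neopentyl β-carbon C8 may be slow, and discrimination between the methyl and silyloxymethyl faces may be poor.
- Fallback from 18 back to 20: nucleophilic epoxidation with t-BuOOH and DBU, a small reagent with a different trajectory, gives the epoxy ketone F7. Reductive opening at C9 with Na[PhSeB(OEt)3] in EtOH–AcOH gives 20.

## Further compounds

F1 | step 11 | bis(trimethylsilyl) dienol ether of 15 | C1=CC(O[Si](C)(C)C)=C(C)[C@H]2C=CC(O[Si](C)(C)C)=C[C@H]2[C@@]1(C)CO[Si](C)(C)C(C)(C)C
F2 | step 11 | C16 bromo enone with ring B trimethylsilyl dienol ether (bromine trans to C22) | C1=CC(O[Si](C)(C)C)=C(C)[C@H]2C=CC(=O)[C@H](Br)[C@H]2[C@@]1(C)CO[Si](C)(C)C(C)(C)C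
F3 | step 4 | methyl ester of 6 | COC(=O)C[C@H]1C=CCC[C@H]1C(C(C)=O)C(=O)OC
F4 | step 10 | C17 allylic alcohol of 14 | C1=CC(=O)C(C)[C@H]2C=CC(O)C[C@H]2[C@@]1(C)CO[Si](C)(C)C(C)(C)C
F5 | step 12 | C20 phenylthio adduct of 17 | C1=CC(=O)[C@]2(C)[C@@H]3[C@@H]([C@H]2C(=O)CC3Sc2ccccc2)[C@@]1(C)CO[Si](C)(C)C(C)(C)C
F6 | step 12 | hydroxy enone (C8–OH, C10 ketone, ring A enone) | O[C@@H]1CC(=O)[C@]2(C)[C@@H]3[C@@H]([C@H]2C(=O)C=C3)[C@@]1(C)CO[Si](C)(C)C(C)(C)C
F7 | step 13 | C8–C9 epoxy ketone of 18 (oxygen cis to C23) | O1[C@@H]2[C@H]1C(=O)[C@]3(C)[C@@H]4[C@@H]([C@H]3C(=O)C[C@H]4C)[C@@]2(C)CO[Si](C)(C)C(C)(C)C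
A1 | alternative 1 | acetyl-substituted bicyclo[4.1.1]octane (C8–OBn, C10–OMOM, C14–CH2OSiMe2t-Bu, C16 acetyl) | c1ccccc1CO[C@@H]1C[C@@H](OCOC)[C@]2(C)[C@@H](CO[Si](C)(C)C(C)(C)C)[C@@H]([C@H]2C(C)=O)[C@@]1(C)COCc1ccccc1
A2 | alternative 2 | bicyclo[3.1.1]heptan-2-one with silyloxymethyl arm on C12 and quaternary C22 arm on C15 | CC(C)(C)[Si](C)(C)OC[C@]1(C)[C@@H]2[C@@H]([C@H]1C(=O)C[C@H]2C)[C@@](C)(COCc1ccccc1)CO[Si](C)(C)C(C)(C)C
A3 | alternative 3 | tricyclic allylic ketal (C17 dioxolane, C19=C20) | c1ccccc1CO[C@@H]1C[C@@H](O[Si](C)(C)C(C)(C)C)[C@]2(C)[C@@H]3[C@@H]([C@H]2C4(OCCO4)C=C3)[C@@]1(C)COCc1ccccc1
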